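The runs stem from a simulated flask on assumed constants; scatter was added.

Keep the books on partner, and let the earlier runs set the price of each entry.

| flask | starting material | partner | remark | time |
|---|---|---|---|---|
| alpha | 0.084 M | 0.40 M | run made earlier |  |
| gamma | 0.13 M | 0.40 M | run made earlier |  |
| zeta | 0.20 M | 0.30 M | run made earlier |  |
| ochre | 0.20 M | 0.120 M |  | 30 min |
| red | 0.20 M | 0.400 M |  | 30 min |
| green | 0.10 M | 0.400 M |  | 30 min |
| grey | 0.10 M | 0.120 M |  | 30 min |

| run | time / min | target / % | starting material / % |
|---|---|---|---|
| alpha | 4.00 | 86.7 | 0 |
| alpha | 8.00 | 86.7 | 0.1 |
| alpha | 10.0 | 86.7 | 0 |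
| alpha | 15.0 | 86.3 | 0 |
| alpha | 20.0 | 86.9 | 0 |
| gamma | 4.00 | 88.0 | 0.6 |
| gamma | 8.00 | 87.3 | 0.4 |
| gamma | 10.0 | 87.8 | 0.4 |
| gamma | 15.0 | 87.4 | 0 |
| gamma | 20.0 | 87.3 | 0.7 |
| zeta | 4.00 | 89.3 | 3.3 |
| zeta | 8.00 | 92.8 | 0.5 |
| zeta | 12.0 | 92.3 | 0 |
| zeta | 15.0 | 91.9 | 0 |
| zeta | 20.0 | 92.3 | 0.2 |

(scatter of a reading: 0.3 percentage points)

- a reading or a percentage of target counts all its forms, free or not

- all flasks from highest to lowest amount of target, in percent of the starting material charged, at 30 min (ochre / red / green / grey)
- the amount of target, in percent of the starting material charged of the flask you put first, at 30 min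
- the amount of target, in percent of the starting material charged of the flask you put last, at 30 min

In each earlier run target holds flat within the scatter from 8.00 min on, with starting material near zero (zeta: 0.2% at 20.0 min), so I read the missing part of the charge as a parallel route from starting material, and I assume its side product costs two partner. Zeta's last reading is 92.3% target, so loss over target is 0.0834. Its mean [partner], midway between charge and end, is 0.192 M. The quotient is κ, the selectivity factor: side product made per target made, per unit of [partner], here 0.434 M⁻¹. Alpha gives 0.428 M⁻¹ and gamma 0.445 M⁻¹, at other [starting material].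

Each target therefore costs one partner for itself and twice κ[partner] for its side product. In ochre, partner is the limiting reagent, 0.120 M against 0.20 M. Summing that cost down to empty, target takes 0.114 M of the partner. The remainder, at two partner each, buys 0.002922 M of side product, and 0.0831 M of starting material stays unused. The books close at 57.0% target, 1.46% side product and 41.5% starting material. In red, green and grey partner exceeds starting material, so I set the share of target at one over one plus κ times the mean [partner], taken midway between the charge and what one equivalent leaves. That gives red 88.5%, green 86.8% and grey 97.1%.

The forecast gives grey > red > green > ochre, my order too, with 96.3% first and 57% last. For grey it says “The excess is thin” and leaves some starting material unconverted, so its figure is lower than mine, which assumes full conversion.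

The flask gives grey > red > green > ochre, from grey at 96.7% down to ochre at 57.0%.

    crystals ⇌ target, rate k1*(cs1 - [target]) while solid is left; crystals form when [target] > cs1 (solubility = 28.0 mM, k = 17.0 min⁻¹)
    starting material + partner → target (k = 6.80 M⁻¹ min⁻¹)
    starting material + 2 partner → side product (k = 3.00 M⁻² min⁻¹)

Ochre holds 43.0% of its charge as crystals, counted in target, and how little target dissolves makes no difference to ochre's target. Ochre's figure moves when its charge does. The neighbour of ochre with 0.080 M starting material has 1.50 equiv of partner, so its mean [partner] of 0.0800 M and κ give 3.36% side product. That neighbour holds 3.33% side product and 96.7% target.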